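**Retrosynthetic overview**

1. Locants used below: cyclohexane C1 (quaternary; methyl and vinyl), C2 and C3 (CH2), C4 (CH carrying the side chain), C5 (CH2), C6 (CH carrying isopropenyl). Target ⇐ triol 33 (selective bis-acetylation) ⇐ C1 methyl from a CH2OH (tosylate, hydride) and isopropenyl from a masked methyl ketone (methylenation) ⇐ Z-selective Wittig union of α-silyloxy ketone 20 with ylide 26, whose stereocenter is bought as (R)-α-hydroxy-γ-butyrolactone.
2. Ketone 20 ⇐ the only carbocycle-forming event: the C5–C6 bond is made by Lewis-acid addition of the enol-ether carbon of a 2-methyl-4,5-dihydrofuran to the terminal CH2 of a tethered α-methylene ketone (17), giving a cis-fused octahydro-2-benzofuran.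
3. Enabling feature: the temporary dihydrofuran ring O–C(CH3)=CH–C(quaternary)–CH2. It ties the oxygenated carbon that becomes the C1 methyl to the carbon that becomes the isopropenyl carbon; its =CH is the nucleophilic C6. Because this five-membered ring is flat, the four-atom chain on the quaternary carbon can bond only to the face it stands on, so C6 is relayed from C1 and C4 then follows by equilibration.
4. 17 ⇐ dihydrofuran 12 (bromine–lithium exchange, Weinreb amide 14) ⇐ palladium-catalysed asymmetric allylic alkylation of racemic vinyl epoxide 7 with tert-butyl acetoacetate (sets C1) ⇐ N-methoxy-N-methylacetamide, 2,3-dibromopropene, vinylmagnesium bromide.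
5. Ring order: oxirane (step 3, consumed in step 4); dihydrofuran (step 4, temporary); cyclohexane (step 8); the five-membered oxygen ring is opened in step 14.

Key step: step 8

Assumption: the (S,S)-enantiomer of the bis(phosphine) diamide ligand is written for step 4 as the one taken to deliver the (S)-configured quaternary carbon of 10; if the sense of induction is the opposite, the (R,R)-ligand is used with no other change.

**Route**

Step 1
Reactants: 1 N-methoxy-N-methylacetamide; 2 2,3-dibromoprop-1-ene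
Product: 4 4-bromo-N-methoxy-N-methylpent-4-enamide, via lithium enolate 3 (not isolated)
Conditions: LiN(i-Pr)2 (1.05 equiv), THF, −78 °C; then 2, −78 → −30 °C
Reagents that add atoms: none
Why: Alkylation of the amide enolate by SN2 at the allylic CH2Br of 2 (the vinylic bromide is inert) installs the latent 2-lithioalkene handle; no stereocenter is formed.

Step 2
Reactants: 4 4-bromo-N-methoxy-N-methylpent-4-enamide
Product: 6 6-bromohepta-1,6-dien-3-one, via magnesium hemiaminal chelate 5 (not isolated)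
Conditions: CH2=CHMgBr (1.3 equiv), THF, −78 → 0 °C; cold 1 M HCl quench
Reagents that add atoms: vinylmagnesium bromide, C=C[Mg]Br
Why: Weinreb ketone synthesis, in which the chelated tetrahedral intermediate prevents over-addition and the cold acidic quench protonates the released amine so that it cannot add to the vinyl ketone.

Step 3
Reactants: 6 6-bromohepta-1,6-dien-3-one
Product: 7 rac-2-(3-bromobut-3-en-1-yl)-2-ethenyloxirane
Conditions: Me3S+ I− (1.3 equiv), n-BuLi (1.25 equiv), THF, −10 °C; then 6, −10 °C → rt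
Reagents that add atoms: trimethylsulfonium iodide, C[S+](C)C.[I-]
Why: Corey–Chaykovsky epoxidation, in which the unstabilised sulfonium methylide adds 1,2 to the enone carbonyl and closes the oxirane; the new stereocenter is left racemic on purpose because step 4 is stereoconvergent.

Step 4
Reactants: 7 rac-2-(3-bromobut-3-en-1-yl)-2-ethenyloxirane; 8 tert-butyl 3-oxobutanoate
Product: 10 tert-butyl (4S)-4-(3-bromobut-3-en-1-yl)-4-ethenyl-2-methyl-4,5-dihydrofuran-3-carboxylate, via open-chain hydroxy keto ester 9 (not isolated)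
Conditions: Pd2(dba)3·CHCl3 (1 mol%), (S,S)-N,N′-(cyclohexane-1,2-diyl)bis[2-(diphenylphosphanyl)benzamide] (3 mol%), CH2Cl2, rt; then TsOH·H2O (5 mol%), 4 Å MS, rt
Reagents that add atoms: none
Why: Tsuji–Trost asymmetric allylic alkylation run as a dynamic kinetic asymmetric transformation: zerovalent palladium ionises the racemic vinyl epoxide to interconverting π-allyl alkoxides, the alkoxide deprotonates the β-keto ester and steers it to the substituted terminus, and the chiral ligand selects the enantioface, so the quaternary carbon (future C1) is set by the catalyst before acid dehydrates the hemiketal to the push–pull dihydrofuran.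

Step 5
Reactants: 10 tert-butyl (4S)-4-(3-bromobut-3-en-1-yl)-4-ethenyl-2-methyl-4,5-dihydrofuran-3-carboxylate
Product: 12 (4S)-4-(3-bromobut-3-en-1-yl)-4-ethenyl-2-methyl-4,5-dihydrofuran, via dihydrofurancarboxylic acid 11 (not isolated)
Conditions: TsOH·H2O (5 mol%), toluene (0.05 M), 100 °C; K2CO3 quench
Reagents that add atoms: none
Why: Acid-mediated loss of isobutene, then decarboxylation of the β-alkoxyacrylic acid through C-protonation (the cyclic counterpart of β-keto acid decarboxylation); the quaternary stereocenter has no acidic hydrogen, and the nucleophilic carbon of the product enol ether is neopentyl, which should retard acid-catalysed self-condensation.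

Step 6
Reactants: 13 methyl 2-[(tert-butyldimethylsilyl)oxy]acetate
Product: 14 2-[(tert-butyldimethylsilyl)oxy]-N-methoxy-N-methylacetamide
Conditions: MeNH(OMe)·HCl (1.5 equiv), i-PrMgCl (3.0 equiv), THF, −20 → 0 °C
Reagents that add atoms: N,O-dimethylhydroxylamine hydrochloride, CNOC.Cl
Why: Direct Weinreb amidation of a methyl ester by the chloromagnesium amide, which spares the silyl ether.

Step 7
Reactants: 12 (4S)-4-(3-bromobut-3-en-1-yl)-4-ethenyl-2-methyl-4,5-dihydrofuran; 14 2-[(tert-butyldimethylsilyl)oxy]-N-methoxy-N-methylacetamide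
Product: 17 1-[(tert-butyldimethylsilyl)oxy]-5-[(4S)-4-ethenyl-2-methyl-4,5-dihydrofuran-4-yl]-3-methylidenepentan-2-one, via alkenyllithium 15 (not isolated), via lithium hemiaminal chelate 16 (not isolated)
Conditions: t-BuLi (2.05 equiv), Et2O, −78 °C; then 14, −78 → −30 °C; cold sat. aq NH4Cl; used at once
Reagents that add atoms: none
Why: Bromine–lithium exchange on the 2-bromo-1-alkene followed by Weinreb ketone synthesis gives the α-methylene ketone directly, the enol ether serving as a base-stable mask for both the hydroxyl and the methyl ketone.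

Step 8
Reactants: 17 1-[(tert-butyldimethylsilyl)oxy]-5-[(4S)-4-ethenyl-2-methyl-4,5-dihydrofuran-4-yl]-3-methylidenepentan-2-one
Product: 20 2-[(tert-butyldimethylsilyl)oxy]-1-[(3aS,6S,7aS)-3a-ethenyl-1-methoxy-1-methyloctahydro-2-benzofuran-6-yl]ethan-1-one, via oxocarbenium boron enolate zwitterion 18 (not isolated), via C4-epimeric keto ketal mixture 19 (not isolated)
Conditions: BF3·OEt2 (1.1 equiv), CH2Cl2 (0.01 M), −78 °C; MeOH–pyridine, −78 °C → rt; then PPTS (cat.), MeOH, rt; then DBU (0.3 equiv), CH2Cl2, rt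
Reagents that add atoms: methanol, CO
Why: BF3 activates the α-methylene ketone and the enol-ether carbon of the dihydrofuran (future C6) adds to its unsubstituted terminus (C5), giving zwitterion 18, which methanol–pyridine discharges to the mixed methyl ketal and the ketone; this is a Mukaiyama–Michael-type addition, the stepwise branch of the known Lewis-acid reaction of enol ethers with α,β-unsaturated ketones, because the concerted [4+2] adduct would be a strained bridgehead enol ether. The carbocycle closes 6-endo-trig at the enone (C4 and C5 both end in the ring) and exo with respect to the enol ether, and it is formed cis-fused to the five-membered ring. C6 is controlled by the tether: the flat dihydrofuran can be reached by the four-atom chain on quaternary C1 only on the face that carries it, so the new C5–C6 bond is cis to C1–C2, which places the ketal carbon (future isopropenyl carbon) cis to the ring CH2O (future methyl) and trans to vinyl. C4 is set by thermodynamics: the fully substituted ketal carbon locks the chair in which it is equatorial, and DBU equilibration should move the acyl group to the equatorial position cis to it whatever the face of kinetic protonation, while the ketal carbon itself is an inconsequential epimer mixture removed in step 13. The selectivities needed are 1,4- over 1,2-addition (both six-membered closures; secured by the unhindered terminal CH2 against a carbonyl flanked by a fully substituted alkene carbon and CH2OSi) and enol ether over the C1 vinyl group as nucleophile (secured by the far higher nucleophilicity of the enol ether). The ketal formed in the quench also blocks retro-Michael and intramolecular aldol pathways of the 1,5-dicarbonyl array and differentiates the two ketones for step 13.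

Step 9
Reactants: 21 (3R)-3-hydroxyoxolan-2-one [(R)-α-hydroxy-γ-butyrolactone]
Product: 22 (3R)-4-methylpentane-1,3,4-triol
Conditions: MeMgBr (4.5 equiv), THF, 0 °C → rt; sat. aq NH4Cl (minimum), non-aqueous isolation
Reagents that add atoms: methylmagnesium bromide, C[Mg]Br
Why: Double Grignard addition to the lactone carbonyl, in which the α-alkoxide formed first blocks enolisation so that the purchased stereocenter is retained.

Step 10
Reactants: 22 (3R)-4-methylpentane-1,3,4-triol
Product: 23 2-[(4R)-2,2,5,5-tetramethyl-1,3-dioxolan-4-yl]ethan-1-ol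
Conditions: Me2C(OMe)2, PPTS (cat.), acetone, rt; Et3N, then brief aq NaHCO3
Reagents that add atoms: 2,2-dimethoxypropane, COC(C)(C)OC
Why: Thermodynamic acetonide formation should select the five-membered dioxolane of the vicinal secondary/tertiary diol over the six-membered 1,3-dioxane with its axial methyl group, leaving the primary hydroxyl free.

Step 11
Reactants: 23 2-[(4R)-2,2,5,5-tetramethyl-1,3-dioxolan-4-yl]ethan-1-ol
Product: 24 (4R)-4-(2-iodoethyl)-2,2,5,5-tetramethyl-1,3-dioxolane
Conditions: I2, PPh3, imidazole, CH2Cl2, 0 °C → rt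
Reagents that add atoms: iodine, II
Why: Appel-type iodination of the primary alcohol under imidazole buffering, which spares the acetonide.

Step 12
Reactants: 24 (4R)-4-(2-iodoethyl)-2,2,5,5-tetramethyl-1,3-dioxolane
Product: 25 triphenyl{2-[(4R)-2,2,5,5-tetramethyl-1,3-dioxolan-4-yl]ethyl}phosphonium iodide
Conditions: PPh3 (1.2 equiv), K2CO3 (cat.), MeCN, 80 °C
Reagents that add atoms: triphenylphosphine, c1ccc(cc1)P(c1ccccc1)c1ccccc1
Why: SN2 quaternisation of the phosphine by the primary iodide; the ether oxygen is γ to phosphorus, so the derived ylide cannot β-eliminate.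

Step 13
Reactants: 20 2-[(tert-butyldimethylsilyl)oxy]-1-[(3aS,6S,7aS)-3a-ethenyl-1-methoxy-1-methyloctahydro-2-benzofuran-6-yl]ethan-1-one; 25 triphenyl{2-[(4R)-2,2,5,5-tetramethyl-1,3-dioxolan-4-yl]ethyl}phosphonium iodide
Product: 28 (3aS,6S,7aS)-6-{(2Z)-1-[(tert-butyldimethylsilyl)oxy]-4-[(4R)-2,2,5,5-tetramethyl-1,3-dioxolan-4-yl]but-2-en-2-yl}-3a-ethenyl-1-methyloctahydro-2-benzofuran-1-ol, via phosphorus ylide 26 (not isolated), via Z-olefin methyl ketal 27 (not isolated)
Conditions: 25 (1.6 equiv), NaN(SiMe3)2 (1.5 equiv), THF, 0 °C; then 20, −78 °C → rt; then PPTS (cat.), acetone–H2O 4:1, rt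
Reagents that add atoms: water, O
Why: Wittig olefination of an α-silyloxy ketone with a non-stabilised ylide, a combination known to place the ylide substituent cis to the alkoxymethyl group (here also the smaller ketone substituent) and thus to give the Z-trisubstituted olefin, after which mild aqueous acid hydrolyses only the mixed cyclic ketal while the acetonide is held by the acetone solvent.

Step 14
Reactants: 28 (3aS,6S,7aS)-6-{(2Z)-1-[(tert-butyldimethylsilyl)oxy]-4-[(4R)-2,2,5,5-tetramethyl-1,3-dioxolan-4-yl]but-2-en-2-yl}-3a-ethenyl-1-methyloctahydro-2-benzofuran-1-ol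
Product: 30 [(1S,2R,4S)-4-{(2Z)-1-[(tert-butyldimethylsilyl)oxy]-4-[(4R)-2,2,5,5-tetramethyl-1,3-dioxolan-4-yl]but-2-en-2-yl}-1-ethenyl-2-(prop-1-en-2-yl)cyclohexyl]methanol, via ring-opened keto alkoxide 29 (not isolated)
Conditions: Ph3PCH3Br (5 equiv), KOt-Bu (4.8 equiv), THF, 0 → 50 °C
Reagents that add atoms: methyltriphenylphosphonium bromide, C[P+](c1ccccc1)(c1ccccc1)c1ccccc1.[Br-]
Why: Wittig methylenation of the methyl ketone that is in equilibrium with the lactol alkoxide; should C6 enolise, it returns to the favoured arrangement with acetyl equatorial and cis to the equatorial C4 side chain, so its configuration is not at risk.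

Step 15
Reactants: 30 [(1S,2R,4S)-4-{(2Z)-1-[(tert-butyldimethylsilyl)oxy]-4-[(4R)-2,2,5,5-tetramethyl-1,3-dioxolan-4-yl]but-2-en-2-yl}-1-ethenyl-2-(prop-1-en-2-yl)cyclohexyl]methanol
Product: 31 [(1S,2R,4S)-4-{(2Z)-1-[(tert-butyldimethylsilyl)oxy]-4-[(4R)-2,2,5,5-tetramethyl-1,3-dioxolan-4-yl]but-2-en-2-yl}-1-ethenyl-2-(prop-1-en-2-yl)cyclohexyl]methyl 4-methylbenzenesulfonate
Conditions: TsCl (2 equiv), Et3N, DMAP (cat.), CH2Cl2, rt
Reagents that add atoms: p-toluenesulfonyl chloride, Cc1ccc(cc1)S(Cl)(=O)=O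
Why: Sulfonylation of the primary neopentyl alcohol under basic conditions, which avoids acid-induced addition of the hydroxyl to the neighbouring isopropenyl group.

Step 16
Reactants: 31 [(1S,2R,4S)-4-{(2Z)-1-[(tert-butyldimethylsilyl)oxy]-4-[(4R)-2,2,5,5-tetramethyl-1,3-dioxolan-4-yl]but-2-en-2-yl}-1-ethenyl-2-(prop-1-en-2-yl)cyclohexyl]methyl 4-methylbenzenesulfonate
Product: 32 tert-butyl{[(2Z)-2-[(1S,3R,4R)-4-ethenyl-4-methyl-3-(prop-1-en-2-yl)cyclohexyl]-4-[(4R)-2,2,5,5-tetramethyl-1,3-dioxolan-4-yl]but-2-en-1-yl]oxy}dimethylsilane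
Conditions: LiEt3BH (4 equiv), THF, 0 → 60 °C
Reagents that add atoms: none
Why: SN2 hydride displacement of the neopentyl tosylate by lithium triethylborohydride, a polar path chosen because a radical deoxygenation would trigger 1,2-vinyl migration through the homoallyl–cyclopropylcarbinyl manifold; the C1 methyl is thereby revealed without touching any stereocenter.

Step 17
Reactants: 32 tert-butyl{[(2Z)-2-[(1S,3R,4R)-4-ethenyl-4-methyl-3-(prop-1-en-2-yl)cyclohexyl]-4-[(4R)-2,2,5,5-tetramethyl-1,3-dioxolan-4-yl]but-2-en-1-yl]oxy}dimethylsilane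
Product: 33 (2Z,5R)-2-[(1S,3R,4R)-4-ethenyl-4-methyl-3-(prop-1-en-2-yl)cyclohexyl]-6-methylhept-2-ene-1,5,6-triol
Conditions: TsOH·H2O (0.2 equiv), MeOH, rt
Reagents that add atoms: none
Why: Acid-catalysed methanolysis removes the acetonide and the primary silyl ether in one operation under conditions too mild to protonate the vinyl, isopropenyl or trisubstituted olefins.

Step 18
Reactants: 33 (2Z,5R)-2-[(1S,3R,4R)-4-ethenyl-4-methyl-3-(prop-1-en-2-yl)cyclohexyl]-6-methylhept-2-ene-1,5,6-triol
Product: 34 (2Z,5R)-2-[(1S,3R,4R)-4-ethenyl-4-methyl-3-(prop-1-en-2-yl)cyclohexyl]-6-hydroxy-6-methylhept-2-ene-1,5-diyl diacetate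
Conditions: Ac2O (2.4 equiv), pyridine, CH2Cl2, 0 °C → rt
Reagents that add atoms: acetic anhydride, CC(=O)OC(C)=O
Why: Acylation in which the primary allylic and the secondary hydroxyl are acetylated while the tertiary hydroxyl is inert in the absence of forcing conditions.

**Compound list**

1 | N-methoxy-N-methylacetamide | CC(=O)N(C)OC | starting material
2 | 2,3-dibromoprop-1-ene | BrCC(Br)=C | starting material
3 | lithium enolate of 1 | C=C(O[Li])N(C)OC | intermediate
4 | 4-bromo-N-methoxy-N-methylpent-4-enamide | C=C(Br)CCC(=O)N(C)OC | intermediate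
5 | bromomagnesium 6-bromo-3-[methoxy(methyl)amino]hepta-1,6-dien-3-olate (hemiaminal chelate) | C=CC(O[Mg]Br)(CCC(Br)=C)N(C)OC | intermediate
6 | 6-bromohepta-1,6-dien-3-one | C=CC(=O)CCC(Br)=C | intermediate
7 | rac-2-(3-bromobut-3-en-1-yl)-2-ethenyloxirane | C=CC1(CCC(Br)=C)CO1 | intermediate
8 | tert-butyl 3-oxobutanoate | CC(=O)CC(=O)OC(C)(C)C | starting material
9 | tert-butyl (3S)-2-acetyl-6-bromo-3-ethenyl-3-(hydroxymethyl)hept-6-enoate (both C2 epimers) | C=C[C@@](C(C(C)=O)C(=O)OC(C)(C)C)(CO)CCC(Br)=C | intermediate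
10 | tert-butyl (4S)-4-(3-bromobut-3-en-1-yl)-4-ethenyl-2-methyl-4,5-dihydrofuran-3-carboxylate | C=C[C@@]1(COC(C)=C1C(=O)OC(C)(C)C)CCC(Br)=C | intermediate
11 | (4S)-4-(3-bromobut-3-en-1-yl)-4-ethenyl-2-methyl-4,5-dihydrofuran-3-carboxylic acid | C=C[C@@]1(COC(C)=C1C(=O)O)CCC(Br)=C | intermediate
12 | (4S)-4-(3-bromobut-3-en-1-yl)-4-ethenyl-2-methyl-4,5-dihydrofuran | C=C[C@@]1(COC(C)=C1)CCC(Br)=C | intermediate
13 | methyl 2-[(tert-butyldimethylsilyl)oxy]acetate | COC(=O)CO[Si](C)(C)C(C)(C)C | starting material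
14 | 2-[(tert-butyldimethylsilyl)oxy]-N-methoxy-N-methylacetamide | CON(C)C(=O)CO[Si](C)(C)C(C)(C)C | intermediate
15 | {4-[(4S)-4-ethenyl-2-methyl-4,5-dihydrofuran-4-yl]but-1-en-2-yl}lithium | C=C[C@@]1(COC(C)=C1)CCC([Li])=C | intermediate
16 | lithium hemiaminal chelate from 15 and 14 (lithium alkoxide of the N-methoxy-N-methyl hemiaminal of 17) | C=C[C@@]1(COC(C)=C1)CCC(=C)C(O[Li])(CO[Si](C)(C)C(C)(C)C)N(C)OC | intermediate
17 | 1-[(tert-butyldimethylsilyl)oxy]-5-[(4S)-4-ethenyl-2-methyl-4,5-dihydrofuran-4-yl]-3-methylidenepentan-2-one | C=C[C@@]1(COC(C)=C1)CCC(=C)C(=O)CO[Si](C)(C)C(C)(C)C | intermediate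
18 | cyclised zwitterion: bicyclic oxocarbenium ion (C=O+ in the five-membered ring) carrying the exocyclic trifluoroborate enolate at C4 | C=C[C@@]12CCC(=C(O[B-](F)(F)F)CO[Si](C)(C)C(C)(C)C)C[C@@H]1C(C)=[O+]C2 | intermediate
19 | 2-[(tert-butyldimethylsilyl)oxy]-1-[(3aS,7aS)-3a-ethenyl-1-methoxy-1-methyloctahydro-2-benzofuran-6-yl]ethan-1-one (mixture of epimers at ring position 6) | C=C[C@@]12CCC(C(=O)CO[Si](C)(C)C(C)(C)C)C[C@@H]1C(C)(OC)OC2 | intermediate
20 | 2-[(tert-butyldimethylsilyl)oxy]-1-[(3aS,6S,7aS)-3a-ethenyl-1-methoxy-1-methyloctahydro-2-benzofuran-6-yl]ethan-1-one (both epimers at the ketal carbon) | C=C[C@@]12CC[C@H](C(=O)CO[Si](C)(C)C(C)(C)C)C[C@@H]1C(C)(OC)OC2 | intermediate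
21 | (3R)-3-hydroxyoxolan-2-one | O[C@@H]1CCOC1=O | starting material
22 | (3R)-4-methylpentane-1,3,4-triol | OCC[C@@H](O)C(C)(C)O | intermediate
23 | 2-[(4R)-2,2,5,5-tetramethyl-1,3-dioxolan-4-yl]ethan-1-ol | OCC[C@H]1OC(C)(C)OC1(C)C | intermediate
24 | (4R)-4-(2-iodoethyl)-2,2,5,5-tetramethyl-1,3-dioxolane | ICC[C@H]1OC(C)(C)OC1(C)C | intermediate
25 | triphenyl{2-[(4R)-2,2,5,5-tetramethyl-1,3-dioxolan-4-yl]ethyl}phosphonium iodide | [I-].C(C[P+](c1ccccc1)(c1ccccc1)c1ccccc1)[C@H]1OC(C)(C)OC1(C)C | intermediate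
26 | triphenyl{2-[(4R)-2,2,5,5-tetramethyl-1,3-dioxolan-4-yl]ethylidene}phosphorane | C(C=P(c1ccccc1)(c1ccccc1)c1ccccc1)[C@H]1OC(C)(C)OC1(C)C | intermediate
27 | tert-butyl{[(2Z)-2-[(3aS,6S,7aS)-3a-ethenyl-1-methoxy-1-methyloctahydro-2-benzofuran-6-yl]-4-[(4R)-2,2,5,5-tetramethyl-1,3-dioxolan-4-yl]but-2-en-1-yl]oxy}dimethylsilane (both ketal epimers) | C=C[C@@]12CC[C@H](/C(=C/C[C@H]3OC(C)(C)OC3(C)C)CO[Si](C)(C)C(C)(C)C)C[C@@H]1C(C)(OC)OC2 | intermediate
28 | (3aS,6S,7aS)-6-{(2Z)-1-[(tert-butyldimethylsilyl)oxy]-4-[(4R)-2,2,5,5-tetramethyl-1,3-dioxolan-4-yl]but-2-en-2-yl}-3a-ethenyl-1-methyloctahydro-2-benzofuran-1-ol (both lactol epimers) | C=C[C@@]12CC[C@H](/C(=C/C[C@H]3OC(C)(C)OC3(C)C)CO[Si](C)(C)C(C)(C)C)C[C@@H]1C(C)(O)OC2 | intermediate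
29 | potassium alkoxide of 1-[(1S,2S,5S)-5-{(2Z)-1-[(tert-butyldimethylsilyl)oxy]-4-[(4R)-2,2,5,5-tetramethyl-1,3-dioxolan-4-yl]but-2-en-2-yl}-2-ethenyl-2-(hydroxymethyl)cyclohexyl]ethan-1-one | C=C[C@@]1(CO[K])CC[C@H](/C(=C/C[C@H]2OC(C)(C)OC2(C)C)CO[Si](C)(C)C(C)(C)C)C[C@@H]1C(C)=O | intermediate
30 | [(1S,2R,4S)-4-{(2Z)-1-[(tert-butyldimethylsilyl)oxy]-4-[(4R)-2,2,5,5-tetramethyl-1,3-dioxolan-4-yl]but-2-en-2-yl}-1-ethenyl-2-(prop-1-en-2-yl)cyclohexyl]methanol | C=C[C@@]1(CO)CC[C@H](/C(=C/C[C@H]2OC(C)(C)OC2(C)C)CO[Si](C)(C)C(C)(C)C)C[C@@H]1C(=C)C | intermediate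
31 | [(1S,2R,4S)-4-{(2Z)-1-[(tert-butyldimethylsilyl)oxy]-4-[(4R)-2,2,5,5-tetramethyl-1,3-dioxolan-4-yl]but-2-en-2-yl}-1-ethenyl-2-(prop-1-en-2-yl)cyclohexyl]methyl 4-methylbenzenesulfonate | C=C[C@@]1(COS(=O)(=O)c2ccc(C)cc2)CC[C@H](/C(=C/C[C@H]2OC(C)(C)OC2(C)C)CO[Si](C)(C)C(C)(C)C)C[C@@H]1C(=C)C | intermediate
32 | tert-butyl{[(2Z)-2-[(1S,3R,4R)-4-ethenyl-4-methyl-3-(prop-1-en-2-yl)cyclohexyl]-4-[(4R)-2,2,5,5-tetramethyl-1,3-dioxolan-4-yl]but-2-en-1-yl]oxy}dimethylsilane | C=C[C@@]1(C)CC[C@H](/C(=C/C[C@H]2OC(C)(C)OC2(C)C)CO[Si](C)(C)C(C)(C)C)C[C@@H]1C(=C)C | intermediate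
33 | (2Z,5R)-2-[(1S,3R,4R)-4-ethenyl-4-methyl-3-(prop-1-en-2-yl)cyclohexyl]-6-methylhept-2-ene-1,5,6-triol | C=C[C@@]1(C)CC[C@H](/C(=C/C[C@@H](O)C(C)(C)O)CO)C[C@@H]1C(=C)C | intermediate
34 | (2Z,5R)-2-[(1S,3R,4R)-4-ethenyl-4-methyl-3-(prop-1-en-2-yl)cyclohexyl]-6-hydroxy-6-methylhept-2-ene-1,5-diyl diacetate | C=C[C@@]1(C)CC[C@H](/C(=C/C[C@@H](OC(C)=O)C(C)(C)O)COC(C)=O)C[C@@H]1C(=C)C | target

**Step count and risks**

Total step count: 18. Longest linear sequence: 13 steps (steps 1–5, 7, 8, 13–18); the ylide branch is steps 9–12 and the amide branch is step 6.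

Steps most likely to fail, with fallbacks:

Step 8 (key cyclisation). What may go wrong: the Lewis acid may divert the enol ether into 1,2-addition to the ketone, into intermolecular oligomerisation, or may cause loss of the silyl ether before the carbon–carbon bond forms. The fallback forms the same bond by a radical instead of a polar path; it sets out from 17 and comes back at 19. Iodomethoxylation of the enol ether (N-iodosuccinimide, MeOH, CH2Cl2, −20 °C) would give 1-[(tert-butyldimethylsilyl)oxy]-5-[(3R)-3-ethenyl-4-iodo-5-methoxy-5-methyloxolan-3-yl]-3-methylidenepentan-2-one F1. Slow addition of Bu3SnH with AIBN in benzene at 80 °C would generate the secondary radical at C6, which should close 6-endo on the unsubstituted terminus of the α-methylene ketone (a polarity-matched nucleophilic radical, with the same one-face tether and hence the same cis fusion). Hydrogen transfer then gives keto ketal 19, which is equilibrated with DBU to 20 as in step 8.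

Step 4 (asymmetric allylic alkylation). What may go wrong: insufficient enantioface discrimination on the interconverting π-allyl intermediates once the 2-substituent of the epoxide is larger than methyl. The fallback replaces asymmetric catalysis by classical resolution; it sets out from 7 and 8 and comes back at 12. Alkylation with achiral Pd(PPh3)4 and the same acid work-up would give racemic tert-butyl 4-(3-bromobut-3-en-1-yl)-4-ethenyl-2-methyl-4,5-dihydrofuran-3-carboxylate F2. TFA in CH2Cl2 at 0 °C would give racemic 4-(3-bromobut-3-en-1-yl)-4-ethenyl-2-methyl-4,5-dihydrofuran-3-carboxylic acid F3. Fractional crystallisation with the appropriate 1-phenylethylamine enantiomer would give 1-phenylethylammonium (4S)-4-(3-bromobut-3-en-1-yl)-4-ethenyl-2-methyl-4,5-dihydrofuran-3-carboxylate F4 as the less soluble salt. Cold aqueous citric acid then releases acid 11, which is decarboxylated in toluene at 100 °C to 12.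

Step 16 (hydride displacement). What may go wrong: SN2 at the crowded neopentyl carbon may be so slow that hydride attacks sulfur and returns alcohol 30, or ionisation with vinyl participation may rearrange the skeleton. The fallback is a carbonyl deoxygenation; it sets out from 30 and comes back at 32. Dess–Martin periodinane with NaHCO3 in CH2Cl2 would give (1S,2R,4S)-4-{(2Z)-1-[(tert-butyldimethylsilyl)oxy]-4-[(4R)-2,2,5,5-tetramethyl-1,3-dioxolan-4-yl]but-2-en-2-yl}-1-ethenyl-2-(prop-1-en-2-yl)cyclohexane-1-carbaldehyde F5. Condensation with 1,2-bis(tert-butyldimethylsilyl)hydrazine (Sc(OTf)3 cat.) would give its N-(tert-butyldimethylsilyl)hydrazone F6. KOt-Bu in t-BuOH–DMSO at rt (low-temperature Wolff–Kishner reduction) should then give 32.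

**Further compounds**

F1 | step 8 | 1-[(tert-butyldimethylsilyl)oxy]-5-[(3R)-3-ethenyl-4-iodo-5-methoxy-5-methyloxolan-3-yl]-3-methylidenepentan-2-one (epimers at the iodo and ketal carbons) | C=C[C@@]1(COC(C)(OC)C1I)CCC(=C)C(=O)CO[Si](C)(C)C(C)(C)C
F2 | step 4 | rac-tert-butyl 4-(3-bromobut-3-en-1-yl)-4-ethenyl-2-methyl-4,5-dihydrofuran-3-carboxylate | C=CC1(COC(C)=C1C(=O)OC(C)(C)C)CCC(Br)=C
F3 | step 4 | rac-4-(3-bromobut-3-en-1-yl)-4-ethenyl-2-methyl-4,5-dihydrofuran-3-carboxylic acid | C=CC1(COC(C)=C1C(=O)O)CCC(Br)=C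
F4 | step 4 | 1-phenylethylammonium (4S)-4-(3-bromobut-3-en-1-yl)-4-ethenyl-2-methyl-4,5-dihydrofuran-3-carboxylate (one amine enantiomer; the SMILES omits its configuration) | C=C[C@@]1(COC(C)=C1C(=O)[O-])CCC(Br)=C.CC([NH3+])c1ccccc1
F5 | step 16 | (1S,2R,4S)-4-{(2Z)-1-[(tert-butyldimethylsilyl)oxy]-4-[(4R)-2,2,5,5-tetramethyl-1,3-dioxolan-4-yl]but-2-en-2-yl}-1-ethenyl-2-(prop-1-en-2-yl)cyclohexane-1-carbaldehyde | C=C[C@@]1(C=O)CC[C@H](/C(=C/C[C@H]2OC(C)(C)OC2(C)C)CO[Si](C)(C)C(C)(C)C)C[C@@H]1C(=C)C
F6 | step 16 | N-(tert-butyldimethylsilyl)hydrazone of F5 (E) | C=C[C@@]1(/C=N/N[Si](C)(C)C(C)(C)C)CC[C@H](/C(=C/C[C@H]2OC(C)(C)OC2(C)C)CO[Si](C)(C)C(C)(C)C)C[C@@H]1C(=C)C
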